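The ten-membered carbocycle (C1–C10) is opened at C7–C8: C8 is an allylic carbinol on the β-carbon C7 of the butenolide ring (C6, C7, C11, C12, O), so this bond can be made from an aldehyde and an alkenyl iodide. One chromium-mediated Nozaki–Hiyama–Kishi addition forms C7–C8, the ring and the C8 stereocentre under non-basic conditions that spare the C1–C10 and C4–C5 epoxides. Its precursor is an acyclic β-iodobutenolide that already carries the C13 acetate, a C14 silyl ether, both epoxides, the Z C2=C3 alkene and a β,γ-epoxy aldehyde at C8; it comes from a Sonogashira coupling, two Sharpless epoxidations and an allene iodolactonization.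

Key step: step 18

Remark: atom labels follow the target (C12 lactone carbonyl, C13 acetoxymethyl carbon, C14 hydroxymethyl carbon, C15 methyl; target 1R,4R,5S,6S,8S,10S,2Z); it is assumed that natural L-(+)-tartrate gives the S configuration at the carbinol-bearing epoxide carbons C10 and C5, and zerovalent palladium is used only before the first epoxide exists.

Step 1
Reactants: 1 propargyl alcohol; 2 allylmagnesium bromide
Product: 4 (Z)-2-(iodomethylene)pent-4-en-1-ol, via vinylmagnesium alkoxide 3 (not isolated)
Conditions: 2 (3 equiv), Et2O, 0 °C to reflux; then I2, THF, −40 to 0 °C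
Reagents that add atoms: iodine, II
Why: Hydroxyl-directed anti carbomagnesiation of the propargylic alkoxide places the allyl group on C10 and magnesium on C1 inside a five-membered chelate, so iodinolysis with retention should give the iodide cis to the hydroxymethyl group (Z).

Step 2
Reactants: 5 (Z)-3-methylpent-2-en-4-yn-1-ol
Product: 6 (Z)-3-methylpent-2-en-4-yn-1-yl acetate
Conditions: Ac2O, pyridine, DMAP (cat.), CH2Cl2, 0 °C
Reagents that add atoms: acetic anhydride, CC(=O)OC(C)=O
Why: Routine acylation masks the C6 hydroxyl, so that only the C14 hydroxyl can direct the first epoxidation.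

Step 3
Reactants: 4 (Z)-2-(iodomethylene)pent-4-en-1-ol; 6 (Z)-3-methylpent-2-en-4-yn-1-yl acetate
Product: 7 dienyne (2Z,6Z)-7-(hydroxymethyl)-3-methyldeca-2,6,9-trien-4-yn-1-yl acetate
Conditions: Pd(PPh3)2Cl2 (3 mol %), CuI (6 mol %), Et3N, THF, rt
Reagents that add atoms: none
Why: Sonogashira coupling forms C1–C2 with retention of both alkene geometries and is placed before any epoxide exists, so zerovalent palladium never meets a vinyl or alkynyl epoxide.

Step 4
Reactants: 7 dienyne acetate
Product: 8 (1R,10S)-epoxy alcohol (C1–C10 epoxide of 7 with free C14 hydroxyl)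
Conditions: Ti(OiPr)4 (20 mol %), L-(+)-DIPT (24 mol %), t-BuOOH (decane), 4 Å MS, CH2Cl2, −20 °C
Reagents that add atoms: tert-butyl hydroperoxide, CC(C)(C)OO
Why: Sharpless asymmetric epoxidation directed by the C14 hydroxyl should set 10S and 1R with L-(+)-tartrate, the slim alkynyl group in the cis position keeping this Z-type allylic alcohol a workable substrate while the acetylated C4=C5 alkene and the terminal alkene stay untouched.

Step 5
Reactants: 8 (1R,10S)-epoxy alcohol
Product: 9 C14 tert-butyldiphenylsilyl ether of 8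
Conditions: TBDPSCl, imidazole, DMF, 0 °C to rt
Reagents that add atoms: tert-butyldiphenylsilyl chloride, CC(C)(C)[Si](Cl)(c1ccccc1)c1ccccc1
Why: Silylation of the primary alcohol installs the one protecting group that has to last to the final step and that is more robust than the later C13 silyl ether.

Step 6
Reactants: 9 C14 silyl ether acetate
Product: 10 (1R,10S)-C6 allylic alcohol (acetate removed)
Conditions: K2CO3 (0.2 equiv), MeOH, 0 °C
Reagents that add atoms: none
Why: Mild transesterification frees the C6 hydroxyl without touching the silyl ether or the alkynyl epoxide.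

Step 7
Reactants: 10 C6 allylic alcohol
Product: 11 (1R,4R,5S,10S)-bis-epoxy alkynol (epoxides C1–C10 and C4–C5 flanking the C2≡C3 alkyne)
Conditions: Ti(OiPr)4 (20 mol %), L-(+)-DIPT (24 mol %), t-BuOOH (decane), 4 Å MS, CH2Cl2, −20 °C
Reagents that add atoms: tert-butyl hydroperoxide, CC(C)(C)OO
Why: A second Sharpless asymmetric epoxidation, now directed by the C6 hydroxyl, should set 4R and 5S with the same L-(+)-tartrate, and the minor enantiomer carried from step 4 is converted mainly into a separable diastereomer.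

Step 8
Reactants: 11 bis-epoxy alkynol
Product: 12 (1R,4R,5S,10S,2Z)-bis-epoxy alkenol
Conditions: H2 (1 atm), Pd/CaCO3 poisoned with Pb(OAc)2, quinoline, EtOAc, rt, stopped after one equivalent of H2
Reagents that add atoms: none
Why: Lindlar semihydrogenation adds hydrogen syn to give the Z C2=C3 alkene, the alkyne being bound and reduced ahead of the terminal alkene and the propargylic C–O bonds surviving on the poisoned catalyst.

Step 9
Reactants: 12 bis-epoxy alkenol
Product: 13 (1R,4R,5R,10S,2Z)-epoxy aldehyde (C6 aldehyde; 5R only by change of ranking)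
Conditions: Dess–Martin periodinane, pyridine, CH2Cl2, 0 °C
Reagents that add atoms: none
Why: Buffered Dess–Martin oxidation gives the cis-epoxy aldehyde without epimerization at C5 or opening of the vinyl epoxides.

Step 10
Reactants: 13 epoxy aldehyde; 14 tert-butyldimethyl(prop-2-yn-1-yloxy)silane
Product: 16 (1R,4R,5S,6S,10S,2Z)-propargylic alcohol (C6 carbinol bearing C7≡C11–C13H2OTBS), via lithium acetylide 15 (not isolated)
Conditions: 14, n-BuLi, THF, −78 °C; then 13, −78 °C
Reagents that add atoms: none
Why: Felkin–Anh-controlled acetylide addition (attack anti to the C5–O bond and past H5, reinforced by the cis substituent on C4) should give the anti (erythro) 6S alcohol, which has the C5/C6 relationship of the target.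

Step 11
Reactants: 16 propargylic alcohol
Product: 17 C6 (tributylstannyl)methyl ether of 16
Conditions: KH, Bu3SnCH2I, 18-crown-6 (cat.), THF, 0 °C
Reagents that add atoms: tributyl(iodomethyl)stannane, CCCC[Sn](CCCC)(CCCC)CI
Why: Williamson etherification of the potassium alkoxide with the reactive iodomethylstannane should outrun Payne migration of the neighbouring epoxide and leaves C6 untouched.

Step 12
Reactants: 17 stannylmethyl ether
Product: 19 (1R,4R,5S,10S,aS)-allenol (C6H=C7=C11 bearing C12H2OH and C13H2OTBS), via α-lithio ether 18 (not isolated)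
Conditions: n-BuLi, THF, −78 °C
Reagents that add atoms: none
Why: Wittig–Still rearrangement, in which tin–lithium exchange gives an α-alkoxy organolithium whose suprafacial [2,3]-sigmatropic shift forms C11–C12 on the side from which the C6–O bond departs, should translate the C6 centre into the (aS) allene axis.

Step 13
Reactants: 19 allenol
Product: 21 (1R,4R,5S,10S,aR)-allenoic acid (C12 carboxylic acid), via allenal 20 (not isolated)
Conditions: TEMPO (20 mol %), PhI(OAc)2 (2.2 equiv), MeCN/pH 7 phosphate buffer, rt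
Reagents that add atoms: water, O
Why: Oxoammonium oxidation of the primary allenic alcohol to the aldehyde and of its hydrate to the acid proceeds under neutral conditions that keep the allene axis, the epoxides and both silyl ethers.

Step 14
Reactants: 21 allenoic acid
Product: 22 (1R,4R,5S,6R,10S,2Z)-β-iodobutenolide (I on C7; C13 OTBS; C14 OTBDPS; allyl on C10)
Conditions: I2, NaHCO3, MeCN, 0 °C, dark
Reagents that add atoms: iodine, II
Why: Iodolactonization of the 2,3-allenoic acid, in which the carboxylate closes the five-membered ring by anti attack at C6 from its own side of the iodine-activated C6=C7 bond, should put iodine on C7 and return the axis to a C6 centre with the oxygen where the hydroxyl of 16 stood (6R only because iodine raises the rank of C7).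

Step 15
Reactants: 22 β-iodobutenolide
Product: 23 C13 alcohol
Conditions: HF·pyridine, pyridine, THF, 0 °C
Reagents that add atoms: none
Why: Buffered fluoride desilylation removes the unhindered primary TBS ether far faster than the neopentyl-type TBDPS ether.

Step 16
Reactants: 23 C13 alcohol
Product: 24 C13 acetate
Conditions: Ac2O, pyridine, CH2Cl2, 0 °C to rt
Reagents that add atoms: acetic anhydride, CC(=O)OC(C)=O
Why: Acylation installs the acetate of the target before the ring closure, so that only two steps follow the key step.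

Step 17
Reactants: 24 C13 acetate
Product: 26 seco aldehyde (1R,4R,5S,6R,10S,2Z; C8 aldehyde), via terminal diol 25 (not isolated)
Conditions: OsO4 (2 mol %), NaIO4 (4 equiv), 2,6-lutidine, 1,4-dioxane/H2O, rt; used at once
Reagents that add atoms: OsO4, O=[Os](=O)(=O)=O; sodium periodate, [Na+].[O-][I](=O)(=O)=O
Why: Lemieux–Johnson oxidation should dihydroxylate the monosubstituted terminal alkene in preference to the hindered, epoxide-flanked Z alkene and the electron-poor iodobutenolide, and periodate cleaves the diol to the C8 aldehyde.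

Step 18
Reactants: 26 seco aldehyde
Product: 28 (1R,4R,5S,6S,8S,10S,2Z)-macrocyclic C8 alcohol, via alkenylchromium dichloride 27 (not isolated)
Conditions: CrCl2 (12 equiv), NiCl2 (0.1 equiv), degassed DMSO, rt, slow addition of 26 to 0.003 M
Reagents that add atoms: none
Why: Nozaki–Hiyama–Kishi reaction: CrCl2 reduces NiCl2 to zerovalent nickel, which adds oxidatively to the activated C7–I bond; transmetalation gives an alkenyl species of trivalent chromium that adds to the C8 aldehyde and forms C7–C8. The closest known reaction type is the intramolecular Ni/Cr coupling of alkenyl iodides, β-iodo enoates included, with aldehydes to medium and large rings. The ten-membered carbocycle closes in a 10-exo-trig mode, helped by the butenolide, the Z alkene and the two epoxides, which leave few rotatable bonds between C7 and C8. The C8 stereocentre is under substrate control: C9 must reach C8 from the butenolide face that carries C5 (fixed by C6 and the C1–C10 epoxide), and the chromium-bound oxygen is expected to lie in the lactone plane turned toward C13 and away from the substituted C6, which leads to 8S. The step needs chemoselectivity and face selectivity: the reagent is not basic, so the β,γ-epoxy aldehyde, the acidic C6–H, both epoxides and the acetate should survive, organochromium adds only to the aldehyde, and high dilution suppresses oligomers. A chiral sulfonamide ligand on chromium can reinforce the facial preference.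

Step 19
Reactants: 28 macrocyclic C8 alcohol
Product: 29 C8 methacrylate
Conditions: methacrylic anhydride, Et3N, DMAP (cat.), CH2Cl2, 0 °C to rt
Reagents that add atoms: methacrylic anhydride, CC(=C)C(=O)OC(=O)C(C)=C
Why: DMAP-catalysed acylation esterifies the only free hydroxyl with retention at C8.

Step 20
Reactants: 29 C8 methacrylate
Product: 30 target CNP0207684.1
Conditions: HF·pyridine, pyridine, THF, 0 °C to rt
Reagents that add atoms: none
Why: Buffered fluoride desilylation frees the C14 hydroxyl under conditions that should leave both esters, both epoxides and the butenolide intact.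

Compound list
1 | propargyl alcohol | C#CCO | starting material
2 | allylmagnesium bromide | C=CC[Mg]Br | starting material
3 | vinylmagnesium alkoxide (cyclic chelate, Mg bridging C1 and the C14 oxygen) | C=CCC1=C[Mg]OC1 | intermediate (not isolated)
4 | (Z)-2-(iodomethylene)pent-4-en-1-ol | OC/C(CC=C)=C\I | intermediate
5 | (Z)-3-methylpent-2-en-4-yn-1-ol | C#C/C(C)=C\CO | starting material
6 | (Z)-3-methylpent-2-en-4-yn-1-yl acetate | C#C/C(C)=C\COC(C)=O | intermediate
7 | (2Z,6Z)-7-(hydroxymethyl)-3-methyldeca-2,6,9-trien-4-yn-1-yl acetate | OC/C(CC=C)=C\C#C/C(C)=C\COC(C)=O | intermediate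
8 | (1R,10S)-epoxy alcohol: (Z)-5-[(2R,3S)-3-allyl-3-(hydroxymethyl)oxiran-2-yl]-3-methylpent-2-en-4-yn-1-yl acetate | C=CC[C@@]1(CO)O[C@@H]1C#C/C(C)=C\COC(C)=O | intermediate
9 | C14 TBDPS ether of 8 | C=CC[C@@]1(CO[Si](c2ccccc2)(c2ccccc2)C(C)(C)C)O[C@@H]1C#C/C(C)=C\COC(C)=O | intermediate
10 | (1R,10S)-C6 allylic alcohol (9 without the acetyl group) | C=CC[C@@]1(CO[Si](c2ccccc2)(c2ccccc2)C(C)(C)C)O[C@@H]1C#C/C(C)=C\CO | intermediate
11 | (1R,4R,5S,10S)-bis-epoxy alkynol | C=CC[C@@]1(CO[Si](c2ccccc2)(c2ccccc2)C(C)(C)C)O[C@@H]1C#C[C@@]1(C)O[C@H]1CO | intermediate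
12 | (1R,4R,5S,10S,2Z)-bis-epoxy alkenol | C=CC[C@@]1(CO[Si](c2ccccc2)(c2ccccc2)C(C)(C)C)O[C@@H]1/C=C\[C@@]1(C)O[C@H]1CO | intermediate
13 | (1R,4R,5R,10S,2Z)-epoxy aldehyde (C6 aldehyde) | C=CC[C@@]1(CO[Si](c2ccccc2)(c2ccccc2)C(C)(C)C)O[C@@H]1/C=C\[C@@]1(C)O[C@H]1C=O | intermediate
14 | tert-butyldimethyl(prop-2-yn-1-yloxy)silane | C#CCO[Si](C)(C)C(C)(C)C | starting material
15 | lithium acetylide of 14 | [Li]C#CCO[Si](C)(C)C(C)(C)C | intermediate (not isolated)
16 | (1R,4R,5S,6S,10S,2Z)-propargylic alcohol | C=CC[C@@]1(CO[Si](c2ccccc2)(c2ccccc2)C(C)(C)C)O[C@@H]1/C=C\[C@@]1(C)O[C@H]1[C@@H](O)C#CCO[Si](C)(C)C(C)(C)C | intermediate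
17 | C6 (tributylstannyl)methyl ether of 16 | C=CC[C@@]1(CO[Si](c2ccccc2)(c2ccccc2)C(C)(C)C)O[C@@H]1/C=C\[C@@]1(C)O[C@H]1[C@@H](OC[Sn](CCCC)(CCCC)CCCC)C#CCO[Si](C)(C)C(C)(C)C | intermediate
18 | α-lithio ether (C6–O–CH2Li) | C=CC[C@@]1(CO[Si](c2ccccc2)(c2ccccc2)C(C)(C)C)O[C@@H]1/C=C\[C@@]1(C)O[C@H]1[C@@H](OC[Li])C#CCO[Si](C)(C)C(C)(C)C | intermediate (not isolated)
19 | (1R,4R,5S,10S,aS)-allenol (C12H2OH and C13H2OTBS on C11) | C=CC[C@@]1(CO[Si](c2ccccc2)(c2ccccc2)C(C)(C)C)O[C@@H]1/C=C\[C@@]1(C)O[C@H]1C([H])=[C@@]=C(CO)CO[Si](C)(C)C(C)(C)C | intermediate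
20 | (aR)-allenal (C12 aldehyde) | C=CC[C@@]1(CO[Si](c2ccccc2)(c2ccccc2)C(C)(C)C)O[C@@H]1/C=C\[C@@]1(C)O[C@H]1C([H])=[C@@]=C(C=O)CO[Si](C)(C)C(C)(C)C | intermediate (not isolated)
21 | (1R,4R,5S,10S,aR)-allenoic acid | C=CC[C@@]1(CO[Si](c2ccccc2)(c2ccccc2)C(C)(C)C)O[C@@H]1/C=C\[C@@]1(C)O[C@H]1C([H])=[C@@]=C(C(=O)O)CO[Si](C)(C)C(C)(C)C | intermediate
22 | (1R,4R,5S,6R,10S,2Z)-β-iodobutenolide, C13 OTBS | C=CC[C@@]1(CO[Si](c2ccccc2)(c2ccccc2)C(C)(C)C)O[C@@H]1/C=C\[C@@]1(C)O[C@H]1[C@H]1OC(=O)C(CO[Si](C)(C)C(C)(C)C)=C1I | intermediate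
23 | β-iodobutenolide, C13 alcohol | C=CC[C@@]1(CO[Si](c2ccccc2)(c2ccccc2)C(C)(C)C)O[C@@H]1/C=C\[C@@]1(C)O[C@H]1[C@H]1OC(=O)C(CO)=C1I | intermediate
24 | β-iodobutenolide, C13 acetate | C=CC[C@@]1(CO[Si](c2ccccc2)(c2ccccc2)C(C)(C)C)O[C@@H]1/C=C\[C@@]1(C)O[C@H]1[C@H]1OC(=O)C(COC(C)=O)=C1I | intermediate
25 | terminal diol from dihydroxylation of the allyl group of 24 (both epimers at the new carbinol) | OCC(O)C[C@@]1(CO[Si](c2ccccc2)(c2ccccc2)C(C)(C)C)O[C@@H]1/C=C\[C@@]1(C)O[C@H]1[C@H]1OC(=O)C(COC(C)=O)=C1I | intermediate (not isolated)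
26 | seco aldehyde (1R,4R,5S,6R,10S,2Z) with β-iodobutenolide | O=CC[C@@]1(CO[Si](c2ccccc2)(c2ccccc2)C(C)(C)C)O[C@@H]1/C=C\[C@@]1(C)O[C@H]1[C@H]1OC(=O)C(COC(C)=O)=C1I | intermediate
27 | alkenylchromium dichloride (Cr on C7 in place of I) | O=CC[C@@]1(CO[Si](c2ccccc2)(c2ccccc2)C(C)(C)C)O[C@@H]1/C=C\[C@@]1(C)O[C@H]1[C@H]1OC(=O)C(COC(C)=O)=C1[Cr](Cl)Cl | intermediate (not isolated)
28 | (1R,4R,5S,6S,8S,10S,2Z)-ten-membered C8 alcohol with butenolide | O[C@H]1C[C@@]2(CO[Si](c3ccccc3)(c3ccccc3)C(C)(C)C)O[C@@H]2/C=C\[C@@]2(C)O[C@H]2[C@H]2OC(=O)C(COC(C)=O)=C12 | intermediate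
29 | C8 methacrylate of 28 | C=C(C)C(=O)O[C@H]1C[C@@]2(CO[Si](c3ccccc3)(c3ccccc3)C(C)(C)C)O[C@@H]2/C=C\[C@@]2(C)O[C@H]2[C@H]2OC(=O)C(COC(C)=O)=C12 | intermediate
30 | CNP0207684.1 | C=C(C)C(=O)O[C@H]1C[C@@]2(CO)O[C@@H]2/C=C\[C@@]2(C)O[C@H]2[C@H]2OC(=O)C(COC(C)=O)=C12 | target

Total step count: 20. Longest linear sequence: 19 steps (5 to 30 by steps 2 to 20; the branch from 1 is step 1).

Steps most likely to fail

1. Step 18. The alkenylchromium may add to the other face of the C8 aldehyde, so that the ring closes with the wrong configuration at C8 or as an epimer mixture. The fallback sets out from 26: the cyclization is run as in step 18, and the separated 8-epi alcohol F1 is esterified under Mitsunobu conditions (methacrylic acid, PPh3, DIAD, toluene, 0 °C). Substitution with inversion at C8 should give the methacrylate 29, where the route is rejoined; the stereocentre is then set in a stereospecific C–O substitution and not in the C–C bond formation.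

2. Step 12. The organolithium from tin–lithium exchange, or n-BuLi itself, may open a vinyl epoxide or undergo a [1,2] shift in place of the [2,3] rearrangement. The fallback sets out from 16 and uses the anti pathway of a palladium carbonylation, which needs the opposite C6 configuration. Mitsunobu reaction with 4-nitrobenzoic acid (PPh3, DIAD) gives the inverted 4-nitrobenzoate F2; methanolysis (K2CO3, MeOH, 0 °C) gives the 6-epi alcohol F3; MsCl and Et3N at −40 °C give the mesylate F4. Carbonylation with Pd(PPh3)4 (5 mol %) under CO (1 atm) in THF/H2O (anti SN2′ oxidative addition, CO insertion, hydrolysis) should give the allenoic acid 21, where the route is rejoined. This path exposes the vinyl epoxides to zerovalent palladium, which is why it is not the first choice.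

3. Step 10. Facial control in the acetylide addition may be weak, so that much of the material ends up with the wrong configuration at C6. The fallback sets out from 13: the crude mixture of 16 and its C6 epimer is oxidized with Dess–Martin periodinane to the ynone F5. Reduction with Zn(BH4)2 in Et2O at −20 °C, a chelation-controlled reduction known to turn α,β-epoxy ketones into anti (erythro) epoxy alcohols, should return 16. Control then comes from hydride delivery to a ketone and not from the carbonyl addition.

Further compounds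
F1 | step 18 | 8-epi alcohol (8R epimer of 28) | O[C@@H]1C[C@@]2(CO[Si](c3ccccc3)(c3ccccc3)C(C)(C)C)O[C@@H]2/C=C\[C@@]2(C)O[C@H]2[C@H]2OC(=O)C(COC(C)=O)=C12
F2 | step 12 | inverted (6R) 4-nitrobenzoate of 16 | C=CC[C@@]1(CO[Si](c2ccccc2)(c2ccccc2)C(C)(C)C)O[C@@H]1/C=C\[C@@]1(C)O[C@H]1[C@H](OC(=O)c1ccc(cc1)[N+](=O)[O-])C#CCO[Si](C)(C)C(C)(C)C
F3 | step 12 | 6-epi (6R) propargylic alcohol | C=CC[C@@]1(CO[Si](c2ccccc2)(c2ccccc2)C(C)(C)C)O[C@@H]1/C=C\[C@@]1(C)O[C@H]1[C@H](O)C#CCO[Si](C)(C)C(C)(C)C
F4 | step 12 | (6R) propargylic mesylate | C=CC[C@@]1(CO[Si](c2ccccc2)(c2ccccc2)C(C)(C)C)O[C@@H]1/C=C\[C@@]1(C)O[C@H]1[C@H](OS(C)(=O)=O)C#CCO[Si](C)(C)C(C)(C)C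
F5 | step 10 | epoxy ynone (C6 ketone) | C=CC[C@@]1(CO[Si](c2ccccc2)(c2ccccc2)C(C)(C)C)O[C@@H]1/C=C\[C@@]1(C)O[C@H]1C(=O)C#CCO[Si](C)(C)C(C)(C)C
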